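## Retrosynthetic overview

1. Target 10 ⇐ O-methylation of epoxy alcohol 9 (C–O bond).
2. 9 ⇐ hydroxyl-directed epoxidation of dienol 8 (the oxirane is the last ring formed).
3. 8 ⇐ key C–O bond: rhodium-catalysed enantioselective anti-SN2′ opening of racemic 7-oxanorbornadiene 6 by benzoic acid, which sets both carbinol centres and unveils the diene.
4. 6 ⇐ reduction and benzoylation of ester 3 ⇐ Diels–Alder reaction of furan with methyl propiolate.
5. Ring order: six-membered carbocycle with its oxygen bridge (step 1), bridge opened (step 4), oxirane closed (step 5).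

Assumption: the SMILES is read as [(1R,2S,3R,6R)-3-(benzoyloxy)-2-methoxy-7-oxabicyclo[4.1.0]hept-4-en-1-yl]methyl benzoate (oxirane and OMe cis, OBz trans to both); racemic 3, 4 and 6 are drawn as the enantiomer that is carried forward.

## Route

Step 1
Reactants: 1 furan; 2 methyl propiolate
Product: 3 rac-methyl 7-oxabicyclo[2.2.1]hepta-2,5-diene-2-carboxylate
Conditions: AlCl3 (0.3 equiv), furan (5 equiv), CH2Cl2, −20 → 0 °C, 1 h; cold aq. NaHCO3 quench
Reagents that add atoms: none
Why: Lewis-acid-catalysed Diels–Alder [4+2] cycloaddition of furan to the LUMO-lowered alkynoate builds the carbocycle with the oxygen bridge and the one-carbon side chain in place; the adduct is chiral but racemic, and no stereocentre is controlled here.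

Step 2
Reactants: 3 rac-methyl 7-oxabicyclo[2.2.1]hepta-2,5-diene-2-carboxylate
Product: 4 rac-(7-oxabicyclo[2.2.1]hepta-2,5-dien-2-yl)methanol
Conditions: iBu2AlH (2.2 equiv), CH2Cl2, −78 °C; aq. potassium sodium tartrate work-up
Reagents that add atoms: none
Why: 1,2-hydride reduction of the conjugated ester by iBu2AlH gives the allylic alcohol, and the non-acidic medium and work-up leave the strained alkenes and the acid-labile oxygen bridge untouched.

Step 3
Reactants: 4 rac-(7-oxabicyclo[2.2.1]hepta-2,5-dien-2-yl)methanol; 5 benzoyl chloride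
Product: 6 rac-(7-oxabicyclo[2.2.1]hepta-2,5-dien-2-yl)methyl benzoate
Conditions: BzCl (1.2 equiv), Et3N (1.5 equiv), DMAP (5 mol %), CH2Cl2, 0 °C
Reagents that add atoms: none
Why: DMAP-catalysed nucleophilic acyl substitution (O-benzoylation) installs the primary benzoate of the target under basic conditions that the oxabicycle tolerates.

Step 4
Reactants: 6 rac-(7-oxabicyclo[2.2.1]hepta-2,5-dien-2-yl)methyl benzoate; 7 benzoic acid
Product: 8 [(5R,6R)-5-(benzoyloxy)-6-hydroxycyclohexa-1,3-dien-1-yl]methyl benzoate
Conditions: [Rh(cod)Cl]2 (2.5 mol %), (R)-1-[(S)-2-(diphenylphosphino)ferrocenyl]ethyldi-tert-butylphosphine (6 mol %), PhCO2H (0.55 equiv), Et3N (10 mol %), THF, 40 °C; chromatography on Et3N-deactivated silica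
Reagents that add atoms: none
Why: Proposed new method: enantiomer-resolving ring opening of a non-benzo-fused, mono-substituted racemic 7-oxanorbornadiene by a carboxylate; monovalent rhodium on the chiral ferrocenyl diphosphine binds the exo face of the unsubstituted C5=C6 bond, inserts with retention into the strained bridgehead C4–O bond remote from the substituted C2 to give a rhodium alkoxide/π-allyl over C4–C6, and benzoate attacks C6 anti to rhodium (SN2′), so the new C–OBz bond is trans to the retained C1–O bond and the 1,3-diene is released; the catalyst is expected to accept only the C4–O bond of the (1S,4R)-enantiomer, giving 8 as the single (5R,6R)-enantiomer in at most 50 % yield while the mirror-image substrate is left behind or diverted to a separable regioisomer (the mirror-image ligand is used if the sense of recognition proves opposite); closest known reaction type: rhodium-catalysed asymmetric ring opening of oxabenzonorbornadienes with carboxylate, alcohol and amine nucleophiles and its regiodivergent resolution of unsymmetrical benzo-fused oxabicycles.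

Step 5
Reactants: 8 [(5R,6R)-5-(benzoyloxy)-6-hydroxycyclohexa-1,3-dien-1-yl]methyl benzoate
Product: 9 [(1S,2S,3R,6R)-3-(benzoyloxy)-2-hydroxy-7-oxabicyclo[4.1.0]hept-4-en-1-yl]methyl benzoate
Conditions: VO(acac)2 (5 mol %), tBuOOH (1.5 equiv, in decane), CH2Cl2, 0 °C
Reagents that add atoms: tert-butyl hydroperoxide, CC(C)(C)OO
Why: Hydroxyl-directed, vanadium-catalysed epoxidation: the C6 hydroxyl binds the pentavalent vanadium alkylperoxide and delivers oxygen to the adjacent trisubstituted C1=C2 bond on its own face, setting both oxirane centres (1S,6R) cis to the hydroxyl; the distal C3=C4 bond is not directed and is deactivated by its allylic benzoate.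

Step 6
Reactants: 9 [(1S,2S,3R,6R)-3-(benzoyloxy)-2-hydroxy-7-oxabicyclo[4.1.0]hept-4-en-1-yl]methyl benzoate
Product: 10 [(1R,2S,3R,6R)-3-(benzoyloxy)-2-methoxy-7-oxabicyclo[4.1.0]hept-4-en-1-yl]methyl benzoate
Conditions: Me3OBF4 (3 equiv), 1,8-bis(dimethylamino)naphthalene (3.5 equiv), 4 Å molecular sieves, CH2Cl2, 0 °C → rt
Reagents that add atoms: trimethyloxonium tetrafluoroborate, C[O+](C)C.F[B-](F)(F)F
Why: O-alkylation with Meerwein's salt, buffered by a non-nucleophilic base, methylates the hindered secondary hydroxyl under non-basic conditions, so the vicinal benzoate should not migrate and no stereocentre is touched.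

## Compound list

1 | furan | c1ccoc1 | starting material
2 | methyl propiolate | C#CC(=O)OC | starting material
3 | rac-methyl 7-oxabicyclo[2.2.1]hepta-2,5-diene-2-carboxylate (racemic; drawn 1S,4R) | COC(=O)C1=C[C@H]2C=C[C@@H]1O2 | intermediate
4 | rac-(7-oxabicyclo[2.2.1]hepta-2,5-dien-2-yl)methanol (racemic; drawn 1S,4R) | OCC1=C[C@H]2C=C[C@@H]1O2 | intermediate
5 | benzoyl chloride | O=C(Cl)c1ccccc1 | starting material
6 | rac-(7-oxabicyclo[2.2.1]hepta-2,5-dien-2-yl)methyl benzoate (racemic; drawn 1S,4R, the enantiomer that reacts in step 4) | O=C(OCC1=C[C@H]2C=C[C@@H]1O2)c1ccccc1 | intermediate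
7 | benzoic acid | OC(=O)c1ccccc1 | starting material
8 | [(5R,6R)-5-(benzoyloxy)-6-hydroxycyclohexa-1,3-dien-1-yl]methyl benzoate | O[C@H]1[C@H](OC(=O)c2ccccc2)C=CC=C1COC(=O)c1ccccc1 | intermediate
9 | [(1S,2S,3R,6R)-3-(benzoyloxy)-2-hydroxy-7-oxabicyclo[4.1.0]hept-4-en-1-yl]methyl benzoate | O[C@H]1[C@H](OC(=O)c2ccccc2)C=C[C@H]2O[C@]21COC(=O)c1ccccc1 | intermediate
10 | [(1R,2S,3R,6R)-3-(benzoyloxy)-2-methoxy-7-oxabicyclo[4.1.0]hept-4-en-1-yl]methyl benzoate | CO[C@H]1[C@H](OC(=O)c2ccccc2)C=C[C@H]2O[C@]21COC(=O)c1ccccc1 | target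

## Step count and risks

Total steps: 6. Longest linear sequence: 6 (from furan and methyl propiolate).

The three steps most likely to fail:

**Step 4 (proposed new ring opening).** Risks are rhodium-induced isomerisation of the oxanorbornadiene to phenols, poor discrimination between the two bridgehead C–O bonds, and aromatisation of 8. The fallback uses only known reaction types, sets out from benzoic acid 7 (with benzoyl chloride 5) and comes back at 8.
- Birch reduction of 7 (Li, liquid NH3, then NH4Cl) gives cyclohexa-2,5-diene-1-carboxylic acid F3.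
- LiAlH4 reduces it to (cyclohexa-2,5-dien-1-yl)methanol F4, which is benzoylated with 5 to (cyclohexa-2,5-dien-1-yl)methyl benzoate F5.
- One equivalent of mCPBA (NaHCO3, CH2Cl2, 0 °C) epoxidises one alkene anti to the side chain, giving rac-[(1R,2R,6S)-7-oxabicyclo[4.1.0]hept-3-en-2-yl]methyl benzoate F6.
- Opening with 7 (PhCO2Cs, DMF, 60 °C) at the oxirane carbon remote from the side chain gives racemic [(1R,5R,6R)-5-(benzoyloxy)-6-hydroxycyclohex-2-en-1-yl]methyl benzoate F7.
- Lipase-catalysed acetylation (Candida antarctica lipase B, vinyl acetate) is taken to convert the unwanted enantiomer into [(1S,5S,6S)-6-(acetyloxy)-5-(benzoyloxy)cyclohex-2-en-1-yl]methyl benzoate F8 and leave the (1R,5R,6R)-alcohol.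
- Br2 (CH2Cl2, −78 °C) adds trans-diaxially to give [(1R,2R,3R,5R,6R)-3-(benzoyloxy)-5,6-dibromo-2-hydroxycyclohexyl]methyl benzoate F9.
- Double anti-dehydrobromination (LiCl, Li2CO3, DMF, 90 °C) gives 8.

**Step 1 (Diels–Alder).** Risks are modest conversion and Lewis-acid isomerisation of the adduct to hydroxybenzoates. The fallback sets out from 1 and 2 and comes back at 3. Compound 2 is brominated (NBS, cat. AgNO3, acetone) to methyl 3-bromopropiolate F1. This much more reactive dienophile adds to furan without a Lewis acid (neat furan, 25–40 °C) to give rac-methyl 3-bromo-7-oxabicyclo[2.2.1]hepta-2,5-diene-2-carboxylate F2. The vinylic bromide is then removed by hydrogenolysis with zerovalent palladium (Pd(PPh3)4, Bu3SnH, THF, rt) to give 3.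

**Step 6 (methylation next to a benzoate and a vinyl oxirane).** Risks are benzoyl migration and oxirane opening.

## Further compounds

F1 | step 1 | methyl 3-bromopropiolate | BrC#CC(=O)OC
F2 | step 1 | rac-methyl 3-bromo-7-oxabicyclo[2.2.1]hepta-2,5-diene-2-carboxylate (racemic; drawn 1S,4R) | COC(=O)C1=C(Br)[C@H]2C=C[C@@H]1O2
F3 | step 4 | cyclohexa-2,5-diene-1-carboxylic acid | OC(=O)C1C=CCC=C1
F4 | step 4 | (cyclohexa-2,5-dien-1-yl)methanol | OCC1C=CCC=C1
F5 | step 4 | (cyclohexa-2,5-dien-1-yl)methyl benzoate | O=C(OCC1C=CCC=C1)c1ccccc1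
F6 | step 4 | rac-[(1R,2R,6S)-7-oxabicyclo[4.1.0]hept-3-en-2-yl]methyl benzoate (racemic; drawn enantiomer leads on) | O=C(OC[C@H]1C=CC[C@@H]2O[C@H]12)c1ccccc1
F7 | step 4 | [(1R,5R,6R)-5-(benzoyloxy)-6-hydroxycyclohex-2-en-1-yl]methyl benzoate (formed racemic, resolved to the drawn enantiomer) | O[C@H]1[C@H](OC(=O)c2ccccc2)CC=C[C@@H]1COC(=O)c1ccccc1
F8 | step 4 | [(1S,5S,6S)-6-(acetyloxy)-5-(benzoyloxy)cyclohex-2-en-1-yl]methyl benzoate | CC(=O)O[C@@H]1[C@@H](OC(=O)c2ccccc2)CC=C[C@H]1COC(=O)c1ccccc1
F9 | step 4 | [(1R,2R,3R,5R,6R)-3-(benzoyloxy)-5,6-dibromo-2-hydroxycyclohexyl]methyl benzoate | O[C@H]1[C@H](OC(=O)c2ccccc2)C[C@@H](Br)[C@H](Br)[C@@H]1COC(=O)c1ccccc1
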